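The ratio of X at 12.0 h to X at 4.00 h in the dusk run is 0.400, so X is a place that molecules leave, not an end point.

| setting | winter | dusk | autumn | elm | maple | ash |
|---|---|---|---|---|---|---|
| G | 1 M | 1 M | 0.50 M | 1.0 M | 1.0 M | 1.0 M |
| D | 1.3 M | 1.3 M | 1.3 M | 1.30 M | 1.30 M | 1.30 M |
| E | 1 M | 1.5 M | 2 M | 2.00 M | 2.00 M | 2.00 M |
| temperature | 80 °C | 102 °C | 80 °C | 90 °C | 70 °C | 110 °C |
| remark | run made earlier | run made earlier | run made earlier |  |  |  |
| time |  |  |  | 20 h | 20 h | 20 h |

- winter (time / h: X / %, G / %): 5.00: 17, 83; 10.0: 26, 73; 12.0: 29, 70; 20.0: 29, 64; 25.0: 29, 60; 30.0: 29, 58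
- dusk (time / h: X / %, G / %): 0.500: 13, 87; 1.50: 22, 77; 3.00: 21, 72; 4.00: 20, 71; 6.00: 13, 72; 8.00: 10, 73; 12.0: 8, 68
- autumn (time / h: X / %, G / %): 2.50: 12, 87; 5.00: 22, 78; 10.0: 27, 69; 15.0: 33, 67; 30.0: 33, 58

(scatter of a reading: 2 percentage points)

1. the flask with the highest amount of X, in percent of the G charged ("all alike" if they lie within 1.5 percentage points) (elm / maple / ash / all alike)
2. final X, as a percentage of the G charged, in elm
3. final X, as a percentage of the G charged, in maple
4. final X, as a percentage of the G charged, in ash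



What do you follow? One molecule of X, and I ask its chance of still being X. The leak is the first-order rate constant of that departure, and dusk reads 0.115 h⁻¹.

But winter's X stays flat, so is there no leak there? There may be one. In winter, G falls from 70 % to 58 % between 12.0 h and 30.0 h while X holds 29 %. If G passes through X, that flow leaves X too, which reads 0.0230 h⁻¹.

And elm? It lies 0.455 of the way from winter to dusk. Interpolating logarithmically, its leak is 0.0477 h⁻¹, the chance per hour that one X molecule goes on.

Molecules are born at different times, aren't they? Yes, so I date them all crudely at the stop of the climb. That is 12.0 h in winter and 1.50 h at dusk, which interpolates to 4.66 h for elm. Survival to 20 h is then 0.481. With 37.5 % of the G charged reacted, interpolated between the last readings of winter and dusk, I reckon elm at 18.0 %.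

Ash? The same reckoning, extrapolated, gives a leak of 0.205 h⁻¹ and about 0.539 %.

Maple? Its stop comes at 30.9 h, later than its reading, so X is still climbing. Its 20 h equals 7.77 h of winter, which puts it between winter's 17 % and 26 %. I commit to maple.

The forecast, higher than mine for elm, gives 21 % for elm, 26 % for maple and 3 % for ash, and names maple: “Maple is probably highest, but elm is uncertain.”

The flasks give 17.6 % in elm, 26.0 % in maple and 0.715 % in ash, so maple stands highest.

    G + D ⇌ X (K = 7.20 M⁻¹, k = 0.0210 M⁻¹ h⁻¹, Ea = 86.0 kJ mol⁻¹, ΔH = −65.0 kJ mol⁻¹)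
    E + D → Z (k = 2.20 × 10⁻⁴ M⁻¹ h⁻¹, Ea = 87.0 kJ mol⁻¹)
    X → J (k = 0.00460 h⁻¹, Ea = 116 kJ mol⁻¹)
    2 D → L (k = 0.0190 M⁻¹ h⁻¹, Ea = 89.0 kJ mol⁻¹)
    (constants at 70 °C)

In elm, 35.8 % of the G charged has reacted, and X holds 0.492 of that. Now the leak goes on: the same elm flask read at 30 h has 10.0 h more, so 0.621 of the X survives, which reckons 10.9 %. That flask shows 12.1 %.

The earlier runs and the new flask are simulated for an exercise, noise included.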